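The six-membered ring is traced back, by cutting the C4–O and C5–O bonds, to a Birch-derived cyclohexa-2,5-dien-1-ol, 5 (locants: C1 OMe, C2=C3, C4 OBz, C5 OAc, C6 carbinol, C7 exocyclic carbon). In 5 the mirror plane of the ring runs through C6, O6, C7 and C3, so the C4=C5 and C1=C2 alkenes are enantiotopic. A chiral hafnium bishydroxamate anchored on O6 epoxidises C4=C5 alone, on the hydroxyl face; one operation closes the oxirane and fixes C4, C5 and C6. The C7 ester stays as spectator because it guards the bis-allylic carbinol against ionisation and aromatisation. Benzoate later inverts C4, and a singlet-oxygen ene reaction places O1 while moving the alkene to C2=C3.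

Key step: step 4

Locants: C1–C7 in the running text always mean the target locants defined above; systematic names carry their own IUPAC numbering.

Assumption: the sense of induction of the bishydroxamate catalyst cannot be assigned in advance for this substrate class. The ligand, N,N′-dihydroxy-N,N′-bis(diphenylacetyl)-trans-cyclohexane-1,2-diamine ("BHA ligand"), is accessible in both antipodes from (R,R)- and (S,S)-cyclohexane-1,2-diamine. The antipode that gives 6 is to be identified in a pilot run with each and is the one used in step 4.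

Step 1
Reactants: 1 benzoic acid
Product: 2 cyclohexa-2,5-diene-1-carboxylic acid
Conditions: Na, liquid NH3, EtOH, −78 °C to −33 °C; NH4Cl; then aq. HCl
Reagents that add atoms: none
Why: Birch reduction: the carboxylate-bearing arene takes up two electrons and is protonated at the ipso and para carbons, which gives the skipped 2,5-diene and no stereocentre.

Step 2
Reactants: 2 cyclohexa-2,5-diene-1-carboxylic acid
Product: 3 methyl cyclohexa-2,5-diene-1-carboxylate
Conditions: MeOH, H2SO4 (cat.), 40 °C, under argon
Reagents that add atoms: methanol, CO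
Why: Fischer esterification under mild acid catalysis should esterify the acid without moving the skipped diene into conjugation, and no stereocentre is involved.

Step 3
Reactants: 3 methyl cyclohexa-2,5-diene-1-carboxylate
Product: 5 methyl 1-hydroxycyclohexa-2,5-diene-1-carboxylate, via potassium dienolate 4 (not isolated)
Conditions: KN(SiMe3)2, THF, −78 °C; then 3-phenyl-2-(phenylsulfonyl)oxaziridine, −78 °C; AcOH quench
Reagents that add atoms: 3-phenyl-2-(phenylsulfonyl)oxaziridine, O=S(=O)(c1ccccc1)N1OC1c1ccccc1
Why: Davis oxidation of an ester enolate: the dienolate should attack the oxaziridine oxygen through its α-carbon (C6), the kinetic site also used when such Birch-derived enolates are alkylated, and C6 stays on the mirror plane so nothing stereogenic forms.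

Step 4
Reactants: 5 methyl 1-hydroxycyclohexa-2,5-diene-1-carboxylate
Product: 6 methyl (1S,2R,6S)-2-hydroxy-7-oxabicyclo[4.1.0]hept-3-ene-2-carboxylate (oxirane cis to the hydroxyl)
Conditions: Hf(OtBu)4 (10 mol %), BHA ligand (12 mol %), tert-butyl hydroperoxide (1.1 equiv, in decane), 4 Å molecular sieves, toluene, 0 °C
Reagents that add atoms: tert-butyl hydroperoxide, CC(C)(C)OO
Why: Proposed new method: the C6 hydroxyl of 5 exchanges onto the tetravalent hafnium centre held by the C2-symmetric bishydroxamate, the hydroperoxide binds the same metal, and its distal oxygen is passed to whichever flanking alkene the chiral pocket places under the peroxide. The closest known reaction type is the hydroxyl-directed asymmetric epoxidation of tertiary allylic alcohols with hafnium or vanadium bishydroxamates, together with the epoxidative desymmetrisation of divinyl carbinols; a cyclohexa-2,5-dien-1-ol bearing an α-ester has not been used in either. The oxirane closes by a concerted suprafacial oxygen-atom transfer ([2+1] addition), so the C4–O and C5–O bonds form on one face in a single step. The face is set by the substrate, since the metal alkoxide tether can deliver oxygen only syn to O6, whereas the choice between the enantiotopic C4=C5 and C1=C2 alkenes, and with it the absolute configuration of C4, C5 and the newly stereogenic C6, is set by the ligand. The step needs group selectivity and mono-epoxidation: the hydroxyl sits on the mirror plane as the only anchor, the C7 ester lowers alkene nucleophilicity so that undirected background oxidation should be negligible and the carbinol should not ionise, and the oxidant is kept near one equivalent. Any over-oxidation should remove mainly the minor enantiomer of 6, whose remaining alkene is the one the catalyst prefers, which would raise enantiomeric purity at some cost in material.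

Step 5
Reactants: 6 methyl (1S,2R,6S)-2-hydroxy-7-oxabicyclo[4.1.0]hept-3-ene-2-carboxylate
Product: 7 (1S,2S,6S)-2-(hydroxymethyl)-7-oxabicyclo[4.1.0]hept-3-en-2-ol
Conditions: NaBH4, MeOH, 0 °C
Reagents that add atoms: none
Why: Borohydride reduction of an α-hydroxy ester, which the neighbouring hydroxyl activates, while oxirane and alkene are inert to NaBH4 and the cis epoxy alcohol geometry rules out a Payne rearrangement, so all three stereocentres persist.

Step 6
Reactants: 7 (1S,2S,6S)-2-(hydroxymethyl)-7-oxabicyclo[4.1.0]hept-3-en-2-ol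
Product: 8 [(1S,2S,6S)-2-hydroxy-7-oxabicyclo[4.1.0]hept-3-en-2-yl]methyl benzoate
Conditions: BzCl (1.05 equiv), pyridine, CH2Cl2, −20 °C to 0 °C
Reagents that add atoms: benzoyl chloride, O=C(Cl)c1ccccc1
Why: Selective acylation with an acid chloride and pyridine: the primary C7 hydroxyl reacts, the tertiary C6 hydroxyl is too hindered to compete at low temperature.

Step 7
Reactants: 8 [(1S,2S,6S)-2-hydroxy-7-oxabicyclo[4.1.0]hept-3-en-2-yl]methyl benzoate; 1 benzoic acid
Product: 9 [(1S,5R,6S)-5-(benzoyloxy)-1,6-dihydroxycyclohex-2-en-1-yl]methyl benzoate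
Conditions: PhCO2H (1.5 equiv), Ti(OiPr)4 (1.5 equiv), CH2Cl2, rt; aq. tartaric acid work-up
Reagents that add atoms: benzoic acid (1), OC(=O)c1ccccc1
Why: Titanium-mediated opening of a 2,3-epoxy alcohol by a carboxylic acid at the oxirane carbon remote from the carbinol: the O6 titanium alkoxide activates the cis oxirane and benzoate attacks C4 in SN2 fashion with inversion, C5 being neopentylic and inductively deactivated, so O4 ends trans to O5 while O5 keeps its cis relation to O6.

Step 8
Reactants: 9 [(1S,5R,6S)-5-(benzoyloxy)-1,6-dihydroxycyclohex-2-en-1-yl]methyl benzoate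
Product: 10 [(1S,5R,6S)-6-acetoxy-5-(benzoyloxy)-1-hydroxycyclohex-2-en-1-yl]methyl benzoate
Conditions: Ac2O (1.2 equiv), pyridine, DMAP (cat.), CH2Cl2, 0 °C
Reagents that add atoms: acetic anhydride, CC(=O)OC(C)=O
Why: Nucleophile-catalysed acetylation (acylpyridinium transfer) takes the secondary C5 hydroxyl and leaves the tertiary C6 hydroxyl, which would need forcing conditions.

Step 9
Reactants: 10 [(1S,5R,6S)-6-acetoxy-5-(benzoyloxy)-1-hydroxycyclohex-2-en-1-yl]methyl benzoate
Product: 11 [(1S,5R,6S)-6-acetoxy-5-(benzoyloxy)-1-[(triethylsilyl)oxy]cyclohex-2-en-1-yl]methyl benzoate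
Conditions: Et3SiOTf, 2,6-lutidine, CH2Cl2, −78 °C to 0 °C
Reagents that add atoms: triethylsilyl trifluoromethanesulfonate, CC[Si](CC)(CC)OS(=O)(=O)C(F)(F)F
Why: Silylation with a silyl triflate and a hindered pyridine base reaches tertiary alcohols without touching esters, and masking O6 removes its hydrogen-bond steering of singlet oxygen and shields its face for the next step.

Step 10
Reactants: 11 [(1S,5R,6S)-6-acetoxy-5-(benzoyloxy)-1-[(triethylsilyl)oxy]cyclohex-2-en-1-yl]methyl benzoate
Product: 13 [(1R,2S,5R,6S)-6-acetoxy-5-(benzoyloxy)-2-hydroxy-1-[(triethylsilyl)oxy]cyclohex-3-en-1-yl]methyl benzoate, via allylic hydroperoxide 12 (not isolated)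
Conditions: O2, tetraphenylporphyrin (cat.), white LED, CDCl3, 0 °C; then PPh3, rt
Reagents that add atoms: dioxygen, O=O
Why: Schenck ene reaction followed by phosphine reduction of the hydroperoxide: oxygen can bond only to C1 because C6 carries no hydrogen, the alkene moves to C2=C3 with suprafacial loss of a C3 hydrogen, and attack on the face opposite the pseudoaxial C6 silyloxy group (the face of the pseudoaxial C3–H in the half-chair with O4 and O5 equatorial) should set C1 with O1 trans to O6.

Step 11
Reactants: 13 [(1R,2S,5R,6S)-6-acetoxy-5-(benzoyloxy)-2-hydroxy-1-[(triethylsilyl)oxy]cyclohex-3-en-1-yl]methyl benzoate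
Product: 14 [(1R,2S,5R,6S)-6-acetoxy-5-(benzoyloxy)-2-methoxy-1-[(triethylsilyl)oxy]cyclohex-3-en-1-yl]methyl benzoate
Conditions: Me3OBF4, 1,8-bis(dimethylamino)naphthalene, 4 Å molecular sieves, CH2Cl2, 0 °C to rt
Reagents that add atoms: trimethyloxonium tetrafluoroborate, C[O+](C)C.F[B-](F)(F)F
Why: O-methylation with a trialkyloxonium salt and a non-nucleophilic amine base proceeds at oxygen without alkoxide formation, so esters should neither cleave nor migrate and the C1–O bond, hence the C1 configuration, is untouched.

Step 12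
Reactants: 14 [(1R,2S,5R,6S)-6-acetoxy-5-(benzoyloxy)-2-methoxy-1-[(triethylsilyl)oxy]cyclohex-3-en-1-yl]methyl benzoate
Product: 15 [(1R,2S,5R,6S)-6-acetoxy-5-(benzoyloxy)-1-hydroxy-2-methoxycyclohex-3-en-1-yl]methyl benzoate (CNP0130888.1)
Conditions: HF·pyridine, THF/pyridine, 0 °C to rt
Reagents that add atoms: none
Why: Fluoride-driven cleavage of the triethylsilyl ether under buffered acidic conditions, which the esters and the allylic ether should tolerate and which should not promote acyl migration to the freed tertiary hydroxyl.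

Compound list
1 | benzoic acid | OC(=O)c1ccccc1 | starting material
2 | cyclohexa-2,5-diene-1-carboxylic acid | OC(=O)C1C=CCC=C1 | intermediate
3 | methyl cyclohexa-2,5-diene-1-carboxylate | COC(=O)C1C=CCC=C1 | intermediate
4 | potassium dienolate of 3, potassium (cyclohexa-2,5-dien-1-ylidene)(methoxy)methanolate | COC([O-])=C1C=CCC=C1.[K+] | intermediate
5 | methyl 1-hydroxycyclohexa-2,5-diene-1-carboxylate | COC(=O)C1(O)C=CCC=C1 | intermediate
6 | methyl (1S,2R,6S)-2-hydroxy-7-oxabicyclo[4.1.0]hept-3-ene-2-carboxylate | COC(=O)[C@@]1(O)C=CC[C@@H]2O[C@H]12 | intermediate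
7 | (1S,2S,6S)-2-(hydroxymethyl)-7-oxabicyclo[4.1.0]hept-3-en-2-ol | OC[C@@]1(O)C=CC[C@@H]2O[C@H]12 | intermediate
8 | [(1S,2S,6S)-2-hydroxy-7-oxabicyclo[4.1.0]hept-3-en-2-yl]methyl benzoate | O=C(OC[C@@]1(O)C=CC[C@@H]2O[C@H]12)c1ccccc1 | intermediate
9 | [(1S,5R,6S)-5-(benzoyloxy)-1,6-dihydroxycyclohex-2-en-1-yl]methyl benzoate | O=C(OC[C@@]1(O)C=CC[C@@H](OC(=O)c2ccccc2)[C@@H]1O)c1ccccc1 | intermediate
10 | [(1S,5R,6S)-6-acetoxy-5-(benzoyloxy)-1-hydroxycyclohex-2-en-1-yl]methyl benzoate | O=C(OC[C@@]1(O)C=CC[C@@H](OC(=O)c2ccccc2)[C@@H]1OC(C)=O)c1ccccc1 | intermediate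
11 | [(1S,5R,6S)-6-acetoxy-5-(benzoyloxy)-1-[(triethylsilyl)oxy]cyclohex-2-en-1-yl]methyl benzoate | O=C(OC[C@@]1(O[Si](CC)(CC)CC)C=CC[C@@H](OC(=O)c2ccccc2)[C@@H]1OC(C)=O)c1ccccc1 | intermediate
12 | [(1S,2S,5R,6S)-6-acetoxy-5-(benzoyloxy)-2-hydroperoxy-1-[(triethylsilyl)oxy]cyclohex-3-en-1-yl]methyl benzoate (same spatial arrangement as 13; the C1 descriptor differs only through ligand priority) | OO[C@H]1C=C[C@@H](OC(=O)c2ccccc2)[C@H](OC(C)=O)[C@@]1(O[Si](CC)(CC)CC)COC(=O)c1ccccc1 | intermediate
13 | [(1R,2S,5R,6S)-6-acetoxy-5-(benzoyloxy)-2-hydroxy-1-[(triethylsilyl)oxy]cyclohex-3-en-1-yl]methyl benzoate | O[C@H]1C=C[C@@H](OC(=O)c2ccccc2)[C@H](OC(C)=O)[C@@]1(O[Si](CC)(CC)CC)COC(=O)c1ccccc1 | intermediate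
14 | [(1R,2S,5R,6S)-6-acetoxy-5-(benzoyloxy)-2-methoxy-1-[(triethylsilyl)oxy]cyclohex-3-en-1-yl]methyl benzoate | CO[C@H]1C=C[C@@H](OC(=O)c2ccccc2)[C@H](OC(C)=O)[C@@]1(O[Si](CC)(CC)CC)COC(=O)c1ccccc1 | intermediate
15 | [(1R,2S,5R,6S)-6-acetoxy-5-(benzoyloxy)-1-hydroxy-2-methoxycyclohex-3-en-1-yl]methyl benzoate | CO[C@H]1C=C[C@@H](OC(=O)c2ccccc2)[C@H](OC(C)=O)[C@@]1(O)COC(=O)c1ccccc1 | target

Total step count: 12. Longest linear sequence: 12 steps (fully linear from benzoic acid).

Steps most likely to fail

Step 4 (the step bearing the label). The catalyst may fail to tell the two enantiotopic alkenes apart, may be tied up by chelation of the α-hydroxy ester, or may carry the oxidation on to the bis-epoxide. The fallback uses known chemistry only, sets out from 5 and returns to the route at 7. Substrate-directed epoxidation with VO(acac)2 and tert-butyl hydroperoxide in CH2Cl2 should give only the syn product, racemic methyl 2-hydroxy-7-oxabicyclo[4.1.0]hept-3-ene-2-carboxylate F1. NaBH4 in methanol should reduce it to racemic 2-(hydroxymethyl)-7-oxabicyclo[4.1.0]hept-3-en-2-ol F2. Esterification of the primary hydroxyl with (1S)-camphanic chloride and pyridine should then give two diastereomers, the (1S,2S,6S)-configured camphanate F3 and the (1R,2R,6R)-configured camphanate F4, to be separated by chromatography or crystallisation. Methanolysis of F3 (K2CO3, MeOH, 0 °C) releases 7, and the route continues with step 6. This gives up the desymmetrisation for a classical resolution through covalent diastereomers, at the price of half the material.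

Step 10. Photooxygenation of an electron-poor 1,2-disubstituted alkene may be so slow that sensitiser bleaching and radical-chain autoxidation overtake the ene pathway, or oxygen may be delivered on the silyloxy face. The fallback sets out from 11 and returns at 13. Epoxidation with mCPBA and NaHCO3 in CH2Cl2, expected anti to the C6 silyloxy group, should give the C1–C2 epoxide of 11 F5. PhSeNa (from PhSeSePh and NaBH4 in EtOH) should open it at C2, away from the quaternary carbon, to the trans hydroxy selenide F6. Oxidation with H2O2 and pyridine in THF and syn elimination of the selenoxide toward C3, away from the carbinol carbon, would then give 13. This replaces the pericyclic oxygenation by a polar epoxide-to-allylic-alcohol transposition.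

Step 7. Under Lewis-acid activation the C7 benzoate carbonyl may take part in opening the oxirane at C5, or acyl groups may migrate or be exchanged on titanium, so that regiocontrol is lost. The fallback sets out from 7 and returns at 9, by moving the oxirane opening ahead of any acylation. The acyl-free epoxy diol 7, bound to titanium as a C6/C7 diolate, is treated with benzoic acid and Ti(OiPr)4 and should give (1R,5S,6S)-5,6-dihydroxy-5-(hydroxymethyl)cyclohex-3-en-1-yl benzoate F7. Selective benzoylation of the primary C7 hydroxyl (BzCl, 2,4,6-collidine, CH2Cl2, −40 °C) would then give 9.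

Further compounds
F1 | step 4 | racemic methyl (1S*,2R*,6S*)-2-hydroxy-7-oxabicyclo[4.1.0]hept-3-ene-2-carboxylate (both enantiomers shown) | COC(=O)[C@@]1(O)C=CC[C@@H]2O[C@H]12.COC(=O)[C@]1(O)C=CC[C@H]2O[C@@H]12
F2 | step 4 | racemic (1S*,2S*,6S*)-2-(hydroxymethyl)-7-oxabicyclo[4.1.0]hept-3-en-2-ol (both enantiomers shown) | OC[C@@]1(O)C=CC[C@@H]2O[C@H]12.OC[C@]1(O)C=CC[C@H]2O[C@@H]12
F3 | step 4 | [(1S,2S,6S)-2-hydroxy-7-oxabicyclo[4.1.0]hept-3-en-2-yl]methyl (1S,4R)-4,7,7-trimethyl-3-oxo-2-oxabicyclo[2.2.1]heptane-1-carboxylate | C[C@]12CC[C@](C(=O)OC[C@@]3(O)C=CC[C@@H]4O[C@H]34)(OC1=O)C2(C)C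
F4 | step 4 | [(1R,2R,6R)-2-hydroxy-7-oxabicyclo[4.1.0]hept-3-en-2-yl]methyl (1S,4R)-4,7,7-trimethyl-3-oxo-2-oxabicyclo[2.2.1]heptane-1-carboxylate | C[C@]12CC[C@](C(=O)OC[C@]3(O)C=CC[C@H]4O[C@@H]34)(OC1=O)C2(C)C
F5 | step 10 | [3-acetoxy-4-(benzoyloxy)-2-[(triethylsilyl)oxy]-7-oxabicyclo[4.1.0]heptan-2-yl]methyl benzoate, the C1–C2 epoxide of 11 with the oxirane oxygen trans to the silyloxy group and the other centres as in 11 | O=C(OC[C@@]1(O[Si](CC)(CC)CC)[C@H]2O[C@H]2C[C@@H](OC(=O)c2ccccc2)[C@@H]1OC(C)=O)c1ccccc1
F6 | step 10 | [6-acetoxy-5-(benzoyloxy)-2-hydroxy-3-(phenylselanyl)-1-[(triethylsilyl)oxy]cyclohexyl]methyl benzoate, hydroxyl trans to the silyloxy group as in 13, selanyl group trans to that hydroxyl, other centres as in 11 | O=C(OC[C@@]1(O[Si](CC)(CC)CC)[C@@H](O)[C@H]([Se]c2ccccc2)C[C@@H](OC(=O)c2ccccc2)[C@@H]1OC(C)=O)c1ccccc1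
F7 | step 7 | (1R,5S,6S)-5,6-dihydroxy-5-(hydroxymethyl)cyclohex-3-en-1-yl benzoate | OC[C@@]1(O)C=CC[C@@H](OC(=O)c2ccccc2)[C@@H]1O
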